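**Plan**
- Cuts, in retrosynthetic order: (i) the ether bond from the spiro-carbon oxygen to the allylic ring-fusion carbon C-3 of the cyclohexene, back to a C-3 ketone and an O-silyl carbinol; (ii) the two C–C bonds of the bicyclo[2.2.2]octane (Diels–Alder) to (R)-sorbicillinol and a 2-silyloxyacrylate ester; (iii) the C-4 O–acyl bond and the aryl–sorbyl bond.
- Forward: shikimic acid → 5-O-TBS-3-dehydroshikimate → 4-O-(2-silyloxyacryloyl) ester; sorbicillin → resolved quinol acetate → sorbicillinol; the cycloaddition builds the bicyclooctane and the spiro carbon; the 1,4-dioxan-2-one is closed last; desilylation.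
- Enabling feature: C-3 is allylic and next to C-4, whose oxygen carries the acyl tether. As a ketone, C-3 lies six atoms from the spiro oxygen (O–C–C(=O)–O–C4–C3), so ketalisation closes the dioxanone and leaves a ring-fused oxocarbenium ion to be reduced.
- Stereochemistry: C-4 and C-5 come from (−)-shikimic acid. C-3 comes from axial hydride delivery anti to the axial H-4 (trans ring fusion, net inversion of shikimate C-3). The carbinol centre comes from resolution. Both bridgeheads and the spiro carbon come from the cycloaddition (approach syn to the carbinol OH, ester endo).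

Key step: step 11

Remark: the cyclohexene is numbered as in shikimic acid (C-1 bears CO2Me, C-3 is the allylic ether carbon). Read from the SMILES, the target has C-3 S, C-4 S, C-5 R, i.e. (−)-shikimate with C-3 inverted, and an R carbinol centre in the sorbicillinol half; the route is built for exactly this enantiomer.

Step 1
Reactants: 1 2,4-dimethylbenzene-1,3-diol; 2 sorbic acid
Product: 3 sorbicillin
Conditions: BF3·OEt2 (excess, neat), 80–110 °C, short reaction time; aqueous work-up
Reagents that add atoms: none
Why: Friedel–Crafts C-acylation (through the aryl sorbate and a Fries-type shift) should occur at C-6, the only open position ortho/para to both hydroxyls, giving the chelated ortho-hydroxy ketone without touching the diene.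

Step 2
Reactants: 3 sorbicillin
Product: 4 racemic sorbicillinol acetate
Conditions: Pb(OAc)4 (1.1 equiv), AcOH/CH2Cl2, 0 °C → rt
Reagents that add atoms: lead(IV) acetate, CC(=O)O[Pb](OC(C)=O)(OC(C)=O)OC(C)=O
Why: Wessely acetoxylation, in which Pb(IV) bound at the free 4-OH should deliver acetate to the adjacent methyl-bearing carbon C-5 (the 2-OH is held in a hydrogen bond to the ketone), gives the stable ortho-quinol acetate as a racemate; the minor C-3 regioisomer is removed by chromatography.

Step 3
Reactants: 4 racemic sorbicillinol acetate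
Product: 5 (R)-sorbicillinol acetate
Conditions: preparative HPLC on amylose tris(3,5-dimethylphenylcarbamate), hexane/i-PrOH, rt; the R enantiomer is kept
Reagents that add atoms: none
Why: Chromatographic resolution of the racemate on a chiral stationary phase (no bond is changed) supplies the R carbinol centre, which cannot racemise because it is quaternary.

Step 4
Reactants: 6 (−)-shikimic acid
Product: 8 methyl 3,4-O-isopropylideneshikimate, via methyl shikimate 7 (not isolated)
Conditions: CSA (cat.), MeOH, reflux; evaporate; 2,2-dimethoxypropane, CSA (cat.), acetone, rt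
Reagents that add atoms: methanol, CO; 2,2-dimethoxypropane, COC(C)(C)OC
Why: Fischer esterification followed by acid-catalysed transketalisation, which should engage only the cis-3,4-diol as a cis-fused dioxolane and leave the trans-disposed 5-OH free; no stereocentre is touched.

Step 5
Reactants: 8 methyl 3,4-O-isopropylideneshikimate
Product: 9 methyl 5-O-TBS-3,4-O-isopropylideneshikimate
Conditions: TBSCl, imidazole, DMF, rt
Reagents that add atoms: tert-butyldimethylsilyl chloride, CC(C)(C)[Si](C)(C)Cl
Why: Standard silyl ether formation at the only free hydroxyl.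

Step 6
Reactants: 9 methyl 5-O-TBS-3,4-O-isopropylideneshikimate
Product: 10 methyl 5-O-TBS-shikimate
Conditions: AcOH/H2O (4:1), 40 °C
Reagents that add atoms: none
Why: Mild acid hydrolysis of the cis-fused acetonide, under which the secondary TBS ether and the methyl ester should survive.

Step 7
Reactants: 10 methyl 5-O-TBS-shikimate
Product: 11 methyl 5-O-TBS-3-dehydroshikimate
Conditions: activated MnO2 (excess), CH2Cl2, rt
Reagents that add atoms: none
Why: Chemoselective MnO2 oxidation of the allylic 3-OH (a γ-hydroxy enoate) in the presence of the saturated 4-OH gives the enone, which sets the oxidation level the key step needs and erases the cis C-3 configuration that must end up trans.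

Step 8
Reactants: 12 pyruvic acid
Product: 14 2-(triethylsilyloxy)acryloyl chloride, via triethylsilyl 2-(triethylsilyloxy)acrylate 13 (not isolated)
Conditions: TESOTf (2.2 equiv), Et3N (2.5 equiv), CH2Cl2, 0 °C; pentane, filtration; (COCl)2 (1.1 equiv), DMF (cat.), CH2Cl2, 0 °C → rt; volatiles removed, used crude
Reagents that add atoms: triethylsilyl triflate, CC[Si](CC)(CC)OS(=O)(=O)C(F)(F)F; oxalyl chloride, ClC(=O)C(Cl)=O
Why: Silyl triflate/amine soft enolisation should give the silyl ester/silyl enol ether, and oxalyl chloride with catalytic DMF converts a silyl ester directly into the acid chloride under neutral conditions, the captodative enol ether being a poor nucleophile toward the Vilsmeier intermediate.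

Step 9
Reactants: 11 methyl 5-O-TBS-3-dehydroshikimate; 14 2-(triethylsilyloxy)acryloyl chloride
Product: 15 methyl 5-O-TBS-4-O-[2-(triethylsilyloxy)acryloyl]-3-dehydroshikimate
Conditions: 14 (1.5 equiv), pyridine (2 equiv), CH2Cl2, −40 → 0 °C
Reagents that add atoms: none
Why: O-Acylation of the secondary α-ketol by nucleophilic acyl substitution, with weak base and low temperature to limit β-elimination of the 5-silyloxy group; C-4 should keep its configuration because the trans-4,5 arrangement is also the thermodynamic one.

Step 10
Reactants: 5 (R)-sorbicillinol acetate; 15 methyl 5-O-TBS-4-O-[2-(triethylsilyloxy)acryloyl]-3-dehydroshikimate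
Product: 17 bicyclo[2.2.2]octane cycloadduct, via (R)-sorbicillinol 16 (not isolated)
Conditions: 5 (2.5 equiv), KOH, THF/H2O, 0 °C; 1 M HCl to pH 3, cold CH2Cl2 extraction, Na2SO4; this solution added over 6 h to 15 (1 equiv) in CH2Cl2, 0 °C → rt
Reagents that add atoms: none
Why: Diels–Alder reaction of the electron-poor hydroxy-dienone 16 with the captodative 2-silyloxyacrylate, in which the CH2 terminus should bond to the unsubstituted diene carbon and the oxygenated carbon to the C(Me) terminus, the dienophile should approach the face carrying the carbinol OH (anti to its methyl) and the ester carbonyl should sit endo, together setting both bridgeheads and the spiro carbon; slow addition of 16 keeps its self-dimerisation down.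

Step 11
Reactants: 17 bicyclo[2.2.2]octane cycloadduct
Product: 19 5-O-TBS ether of the target, via cis-fused cyclic triethylsilyl ketal 18 (not isolated)
Conditions: Et3SiH (3 equiv), TMSOTf (0.3 equiv), CH2Cl2/MeCN (4:1), −40 → −10 °C; pH 7 buffer
Reagents that add atoms: none
Why: TMSOTf activates the C-3 enone carbonyl, the spiro-carbinol oxygen (held six atoms away by the C-4 ester) adds with transfer of its SiEt3 group to give ketal 18, loss of Et3SiO– gives a ring-fused, allyl-conjugated oxocarbenium ion at C-3, and Et3SiH delivers hydride to it. The closest known reaction type is the intramolecular reductive etherification of silyloxy or hydroxy ketones used to build fused cyclic ethers. The 1,4-dioxan-2-one closes by 6-exo-trig attack of oxygen on the C-3 carbonyl from the face syn to O-4, the only face the short tether can reach. The C-3 stereocentre is set afterwards by the hydride, which should enter axially on the face anti to the pseudo-axial H-4 (1,3-related only to the small axial H-5), so that H-3 and H-4 end trans-diaxial and the ring fusion trans with all three ring oxygens equatorial. The step needs chemoselectivity for C-3 among five carbonyl groups and 1,2- over 1,4-hydride delivery: only C-3 can become an alkoxy-stabilised cation through a six-membered ketal, the bicyclic ketones have no oxygen within reach, the enolised sorbyl triketone is a poor hydride acceptor, and attack at C-1 of the conjugated cation is disfavoured by the ester it carries.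

Step 12
Reactants: 19 5-O-TBS ether of the target
Product: 20 target
Conditions: HF·pyridine, pyridine, THF, 0 °C → rt
Reagents that add atoms: none
Why: Fluoride-mediated cleavage of the secondary TBS ether under buffered acidic conditions that the lactone, the methyl ester and the enolised triketone should tolerate (silyl ether deprotection).

**Compound list**
1 | 2,4-dimethylbenzene-1,3-diol (2,4-dimethylresorcinol) | Cc1ccc(O)c(C)c1O | starting material
2 | sorbic acid, (2E,4E)-hexa-2,4-dienoic acid | C/C=C/C=C/C(=O)O | starting material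
3 | sorbicillin, (2E,4E)-1-(2,4-dihydroxy-3,5-dimethylphenyl)hexa-2,4-dien-1-one | C/C=C/C=C/C(=O)c1cc(C)c(O)c(C)c1O | intermediate
4 | racemic sorbicillinol acetate, (±)-3-[(2E,4E)-hexa-2,4-dienoyl]-4-hydroxy-1,5-dimethyl-6-oxocyclohexa-2,4-dien-1-yl acetate | C/C=C/C=C/C(=O)C1=CC(C)(OC(C)=O)C(=O)C(C)=C1O | intermediate
5 | (R)-sorbicillinol acetate, (1R)-enantiomer of 4 | C/C=C/C=C/C(=O)C1=C[C@@](C)(OC(C)=O)C(=O)C(C)=C1O | intermediate
6 | (−)-shikimic acid, (3R,4S,5R)-3,4,5-trihydroxycyclohex-1-ene-1-carboxylic acid | O=C(O)C1=C[C@@H](O)[C@@H](O)[C@H](O)C1 | starting material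
7 | methyl shikimate | COC(=O)C1=C[C@@H](O)[C@@H](O)[C@H](O)C1 | intermediate
8 | methyl 3,4-O-isopropylideneshikimate (5-OH free) | COC(=O)C1=C[C@@H](OC(C)(C)O2)[C@@H]2[C@H](O)C1 | intermediate
9 | methyl 5-O-(tert-butyldimethylsilyl)-3,4-O-isopropylideneshikimate | COC(=O)C1=C[C@@H](OC(C)(C)O2)[C@@H]2[C@H](O[Si](C)(C)C(C)(C)C)C1 | intermediate
10 | methyl 5-O-(tert-butyldimethylsilyl)shikimate (3,4-diol) | COC(=O)C1=C[C@@H](O)[C@@H](O)[C@H](O[Si](C)(C)C(C)(C)C)C1 | intermediate
11 | methyl 5-O-TBS-3-dehydroshikimate, methyl (4S,5R)-5-(tert-butyldimethylsilyloxy)-4-hydroxy-3-oxocyclohex-1-ene-1-carboxylate | COC(=O)C1=CC(=O)[C@@H](O)[C@H](O[Si](C)(C)C(C)(C)C)C1 | intermediate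
12 | pyruvic acid | CC(=O)C(=O)O | starting material
13 | triethylsilyl 2-(triethylsilyloxy)prop-2-enoate | C=C(O[Si](CC)(CC)CC)C(=O)O[Si](CC)(CC)CC | intermediate
14 | 2-(triethylsilyloxy)prop-2-enoyl chloride | C=C(O[Si](CC)(CC)CC)C(Cl)=O | intermediate
15 | methyl (4S,5R)-5-(tert-butyldimethylsilyloxy)-3-oxo-4-{[2-(triethylsilyloxy)acryloyl]oxy}cyclohex-1-ene-1-carboxylate | COC(=O)C1=CC(=O)[C@@H](OC(=O)C(=C)O[Si](CC)(CC)CC)[C@H](O[Si](C)(C)C(C)(C)C)C1 | intermediate
16 | (R)-sorbicillinol, (6R)-4-[(2E,4E)-hexa-2,4-dienoyl]-3,6-dihydroxy-2,6-dimethylcyclohexa-2,4-dien-1-one | C/C=C/C=C/C(=O)C1=C[C@@](C)(O)C(=O)C(C)=C1O | intermediate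
17 | cycloadduct: 11 acylated at O-4 by 5-hydroxy-8-[(2E,4E)-1-hydroxyhexa-2,4-dienylidene]-1,5-dimethyl-6,7-dioxo-2-(triethylsilyloxy)bicyclo[2.2.2]octane-2-carboxylic acid; 5-OH toward the C-2/C-3 bridge, 2-OSiEt3 toward the C-5/C-6 bridge, carboxyl toward the C-7/C-8 bridge | C/C=C/C=C/C(O)=C1/C(=O)[C@@]2(C)C(=O)[C@](C)(O)[C@@H]1C[C@@]2(O[Si](CC)(CC)CC)C(=O)O[C@@H]1C(=O)C=C(C(=O)OC)C[C@H]1O[Si](C)(C)C(C)(C)C | intermediate
18 | cis-fused cyclic ketal: spiro oxygen bonded to C-3 on the face of O-4, C-3 also carrying OSiEt3, 5-O-TBS | C/C=C/C=C/C(O)=C1/C(=O)[C@@]2(C)C(=O)[C@](C)(O)[C@@H]1C[C@]21O[C@]2(O[Si](CC)(CC)CC)C=C(C(=O)OC)C[C@@H](O[Si](C)(C)C(C)(C)C)[C@@H]2OC1=O | intermediate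
19 | 5-O-TBS ether of the target (trans-fused spiro-1,4-dioxan-2-one, C-3 S) | C/C=C/C=C/C(O)=C1/C(=O)[C@@]2(C)C(=O)[C@](C)(O)[C@@H]1C[C@]21O[C@H]2C=C(C(=O)OC)C[C@@H](O[Si](C)(C)C(C)(C)C)[C@@H]2OC1=O | intermediate
20 | target: bicyclo[2.2.2]octane spiro-linked at C-2 to a 1,4-dioxan-2-one that is trans-fused to the methyl 5-hydroxycyclohex-1-ene-1-carboxylate (C-3 S, C-4 S, C-5 R; carbinol R) | C/C=C/C=C/C(O)=C1/C(=O)[C@@]2(C)C(=O)[C@](C)(O)[C@@H]1C[C@]21O[C@H]2C=C(C(=O)OC)C[C@@H](O)[C@@H]2OC1=O | target

**Step count and risks**
Total: 12 steps. Longest linear sequence: 8 steps (6 → 20 through steps 4, 5, 6, 7, 9, 10, 11, 12).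

Most likely to fail:

1. Step 11. Hydride transfer to the Lewis-acid-activated sorbyl trienone, or elimination across C-4/C-5 with aromatisation of the cyclohexenone, may outrun ketal ionisation; the hindered tertiary silyl ether may also fail to engage the ketone. The fallback closes the dioxanone before the cycloaddition, on the simple cyclohexenone; it sets out from 11 and returns at 19. Commercial 3-chloro-2-hydroxypropanoic acid is bis-silylated (TESOTf, Et3N) to triethylsilyl 3-chloro-2-(triethylsilyloxy)propanoate F1 and converted with oxalyl chloride/cat. DMF into 3-chloro-2-(triethylsilyloxy)propanoyl chloride F2. Acylation of 11 (pyridine, CH2Cl2) gives methyl 5-O-TBS-4-O-[3-chloro-2-(triethylsilyloxy)propanoyl]-3-dehydroshikimate F3. The same Et3SiH/TMSOTf reductive etherification, now with a secondary silyl ether and no polyene present, should give the trans-fused 3-(chloromethyl)-1,4-dioxan-2-one F4. DBU-induced loss of HCl gives the exo-methylene dioxanone F5, an α-alkoxyacrylate lactone, whose Diels–Alder reaction with 16 (generated from 5 as in step 10) should give 19.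

2. Step 10. Dimerisation of 16 may outrun the cross-cycloaddition, silyl transfer from the enol ether to the acidic dienone may destroy the dienophile, or endo/exo discrimination at the spiro carbon may be poor with the acyclic dienophile. The fallback runs the cycloaddition with the cheap dienophile 13 in large excess and attaches the cyclohexenone afterwards; it sets out from 13 and 16 (from 5) and returns at 17. Cycloaddition of 16 with 13 (10 equiv, CH2Cl2) gives the triethylsilyl ester cycloadduct F6, whose silyl ester is hydrolysed on mild aqueous work-up to the bicyclic α-silyloxy acid F7. Yamaguchi esterification of F7 with 11 (2,4,6-trichlorobenzoyl chloride, Et3N, DMAP, toluene) gives 17.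

3. Step 9. Base-induced β-elimination of the 5-silyloxy group with aromatisation of 11, or decomposition of the acid chloride 14 (including attack of the Vilsmeier catalyst on its enol ether during its preparation), may prevent clean acylation. The fallback installs the pyruvate first and forms the enol silane afterwards; it sets out from 11 and 12 and returns at 15. Steglich esterification of 11 with 12 (DCC, cat. DMAP, CH2Cl2, 0 °C) gives methyl 5-O-TBS-4-O-pyruvoyl-3-dehydroshikimate F8. Soft enolisation (TESOTf, Et3N, CH2Cl2, −78 °C), which should take the far more readily enolised α-keto ester methyl group in preference to the ring ketone, gives 15.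

**Further compounds**
F1 | step 11 | triethylsilyl 3-chloro-2-(triethylsilyloxy)propanoate | ClCC(O[Si](CC)(CC)CC)C(=O)O[Si](CC)(CC)CC
F2 | step 11 | 3-chloro-2-(triethylsilyloxy)propanoyl chloride | ClCC(O[Si](CC)(CC)CC)C(Cl)=O
F3 | step 11 | methyl 5-O-TBS-4-O-[3-chloro-2-(triethylsilyloxy)propanoyl]-3-dehydroshikimate | COC(=O)C1=CC(=O)[C@@H](OC(=O)C(CCl)O[Si](CC)(CC)CC)[C@H](O[Si](C)(C)C(C)(C)C)C1
F4 | step 11 | trans-fused 3-(chloromethyl)-1,4-dioxan-2-one on the 5-O-TBS cyclohexene ester | ClCC1O[C@H]2C=C(C(=O)OC)C[C@@H](O[Si](C)(C)C(C)(C)C)[C@@H]2OC1=O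
F5 | step 11 | trans-fused 3-methylene-1,4-dioxan-2-one on the 5-O-TBS cyclohexene ester | C=C1O[C@H]2C=C(C(=O)OC)C[C@@H](O[Si](C)(C)C(C)(C)C)[C@@H]2OC1=O
F6 | step 10 | triethylsilyl ester cycloadduct of 16 and 13 | C/C=C/C=C/C(O)=C1/C(=O)[C@@]2(C)C(=O)[C@](C)(O)[C@@H]1C[C@@]2(O[Si](CC)(CC)CC)C(=O)O[Si](CC)(CC)CC
F7 | step 10 | bicyclic 2-(triethylsilyloxy) carboxylic acid | C/C=C/C=C/C(O)=C1/C(=O)[C@@]2(C)C(=O)[C@](C)(O)[C@@H]1C[C@@]2(O[Si](CC)(CC)CC)C(=O)O
F8 | step 9 | methyl 5-O-TBS-4-O-pyruvoyl-3-dehydroshikimate | COC(=O)C1=CC(=O)[C@@H](OC(=O)C(C)=O)[C@H](O[Si](C)(C)C(C)(C)C)C1
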